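Carotenoid numbering is used (primed atoms: 7',8'-dihydro half). Everything rests on the C8'–C9' bond, where the only saturated bridge, C7'H2–C8'H2 on ring C1'–C6', meets the heptaene terminus C9'. The key step exploits this bridge and the identity of the two cyclohexene rings. In one flask a 6'-vinyl ring diene is hydroborated at C8', and the borane is coupled with the C9' iodide of a linear C20 heptaenyne (B-alkyl Suzuki–Miyaura). The uncapped C7 alkyne is then coupled with the ring enol triflate from which the diene was made (Sonogashira). The precursor is an achiral 1-silyl-16-iodo polyene, built from C10-dialdehyde and one C4 iodophosphonate used twice.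

Key step: step 9

Assumption: (4R,6R)-actinol and the all-E C10-dialdehyde, both bulk carotenoid intermediates, are taken as purchasable. All polyene steps are run under argon with exclusion of light.

Step 1
Reactants: 1 (4R,6R)-4-hydroxy-2,2,6-trimethylcyclohexanone ((4R,6R)-actinol)
Product: 2 (4R,6R)-4-(tert-butyldimethylsilyloxy)-2,2,6-trimethylcyclohexanone
Conditions: TBSCl, imidazole, DMF, rt
Reagents that add atoms: tert-butyldimethylsilyl chloride CC(C)(C)[Si](C)(C)Cl
Why: Imidazole-promoted O-silylation of the only hydroxyl group masks it against the amide base, the organometallic reagents and the borane used later, and it does not touch the C4 stereocentre, which is bought in with 1 and becomes C3 and C3' of the target.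

Step 2
Reactants: 2 (4R,6R)-4-(tert-butyldimethylsilyloxy)-2,2,6-trimethylcyclohexanone
Product: 4 (4R)-4-(tert-butyldimethylsilyloxy)-2,6,6-trimethylcyclohex-1-en-1-yl trifluoromethanesulfonate, via lithium enolate 3 (not isolated)
Conditions: LDA, THF, −78 → 0 °C; PhNTf2, −78 °C → rt
Reagents that add atoms: N-phenylbis(trifluoromethanesulfonimide) O=S(=O)(N(c1ccccc1)S(=O)(=O)C(F)(F)F)C(F)(F)F; lithium diisopropylamide [Li+].CC(C)[N-]C(C)C (lithium of 3 only)
Why: Enol triflate formation: the ketone has only one α-hydrogen (at C6), so deprotonation can give only the tetrasubstituted enolate 3, which is O-sulfonylated by the triflimide, while the C6 stereocentre is erased on purpose and the γ-silyloxy group cannot be eliminated.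

Step 3
Reactants: 4 enol triflate; 5 tributyl(vinyl)stannane
Product: 6 tert-butyl(dimethyl){[(1R)-4-ethenyl-3,5,5-trimethylcyclohex-3-en-1-yl]oxy}silane
Conditions: Pd2(dba)3 (cat.), AsPh3, LiCl, NMP, 55 °C
Reagents that add atoms: none
Why: Stille coupling of the hindered cyclohexenyl triflate, for which the weakly donating arsine ligand and chloride are the usual remedy for slow transmetalation, should deliver the twisted 1-vinylcyclohexene without touching the silyl ether.

Step 4
Reactants: 7 but-2-yn-1-ol
Product: 9 (2E)-3-iodobut-2-en-1-ol, via alkenylzirconocene 8 (not isolated)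
Conditions: i-Bu2AlH (1 equiv), THF, 0 °C; Cp2Zr(H)Cl, 0 °C → rt; I2, −78 °C; aqueous work-up
Reagents that add atoms: iodine II; diisobutylaluminium hydride CC(C)C[AlH]CC(C)C (aluminium of 8 only); zirconocene chloride hydride [H][Zr](Cl)(C1C=CC=C1)C1C=CC=C1 (zirconium of 8 only)
Why: Hydrozirconation–iodination: after the hydroxyl is masked in the flask as its bulky diisobutylaluminium alkoxide, Zr–H adds syn across the alkyne with zirconium at the less hindered, methyl-bearing carbon, and iodinolysis with retention should fix the E geometry that becomes 9E and 9'E of the target.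

Step 5
Reactants: 9 (2E)-3-iodobut-2-en-1-ol
Product: 10 diethyl [(2E)-3-iodobut-2-en-1-yl]phosphonate
Conditions: ZnI2 (1.5 equiv), P(OEt)3, THF, reflux
Reagents that add atoms: triethyl phosphite CCOP(OCC)OCC
Why: Zinc iodide-mediated one-flask Michaelis–Arbuzov-type conversion of a primary allylic alcohol into its diethyl phosphonate, in which phosphorus should enter at the unhindered primary carbon and the alkenyl iodide, inert to phosphite without a transition metal, should keep its geometry.

Step 6
Reactants: 10 iodophosphonate; 11 (2E,4E,6E)-2,7-dimethylocta-2,4,6-trienedial (C10-dialdehyde)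
Product: 13 (2E,4E,6E,8E,10E)-11-iodo-2,7-dimethyldodeca-2,4,6,8,10-pentaenal, via phosphonate carbanion 12 (not isolated)
Conditions: 10, NaHMDS, THF, −78 °C; cannulated into 11 (3 equiv), THF, −40 → 0 °C
Reagents that add atoms: sodium hexamethyldisilazide [Na+].C[Si](C)(C)[N-][Si](C)(C)C (sodium of 12 only)
Why: Horner–Wadsworth–Emmons olefination of an allylic phosphonate carbanion, which attacks through its α-carbon (the γ-carbon is fully substituted) and should give C11'=C12' with E geometry, while inverse addition to excess dialdehyde and the lower electrophilicity of the extended product aldehyde favour mono-olefination and the silazide base avoids iodine–metal exchange.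

Step 7
Reactants: 10 iodophosphonate; 14 ethynyltrimethylsilane
Product: 15 diethyl [(2E)-3-methyl-5-(trimethylsilyl)pent-2-en-4-yn-1-yl]phosphonate
Conditions: PdCl2(PPh3)2 (cat.), CuI (cat.), Et3N, THF, rt
Reagents that add atoms: none
Why: Sonogashira coupling of the alkenyl iodide proceeds at room temperature with retention of the E geometry and turns the same C4 module into the C7–C11 unit of the alkyne half, the weak amine base leaving the phosphonate CH2 alone.

Step 8
Reactants: 15 silyl enynyl phosphonate; 13 C14 iodo pentaenal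
Product: 17 [(3E,5E,7E,9E,11E,13E,15E)-16-iodo-3,7,12-trimethylheptadeca-3,5,7,9,11,13,15-heptaen-1-yn-1-yl]trimethylsilane, via phosphonate carbanion 16 (not isolated)
Conditions: 15, NaHMDS, THF, −78 °C; 13, −78 → 0 °C
Reagents that add atoms: sodium hexamethyldisilazide [Na+].C[Si](C)(C)[N-][Si](C)(C)C (sodium of 16 only)
Why: Horner–Wadsworth–Emmons olefination through the α-carbon of the delocalised carbanion 16 should form C11=C12 with E geometry, while the silyl cap removes the acidic alkyne hydrogen and the alkenyl iodide is inert to the silazide base at low temperature.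

Step 9
Reactants: 6 vinyl ring diene; 17 C20 iodo heptaenyne; 4 enol triflate
Product: 21 (3R,3'R)-3,3'-bis(tert-butyldimethylsilyloxy)-7,8-didehydro-7',8'-dihydro-β,β-carotene (all-E), via B-alkyl-9-BBN 18 (not isolated), via C31 silylalkyne 19 (not isolated), via C31 terminal alkyne 20 (not isolated)
Conditions: 6 (1.3 equiv), 9-BBN (1.2 equiv), THF, 0 °C → rt; 3 M aq Cs2CO3, then 17 (1.0 equiv), PdCl2(dppf) (cat.), AsPh3, DMF, rt; MeOH, rt; 4 (1.6 equiv), Pd(PPh3)4 (cat.), CuI (cat.), i-Pr2NH, 40 °C
Reagents that add atoms: 9-borabicyclo[3.3.1]nonane B1C2CCCC1CCC2 (boron unit of 18 only; the product keeps only its hydrogen, at C7')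
Why: 9-BBN adds syn and anti-Markovnikov to the only monosubstituted alkene of 6, placing boron on C8' and hydrogen on C7', so that the vinyl group becomes the saturated C7'–C8' bridge and a C8' nucleophile (18). Pd(0) inserts into the C9'–I bond of 17, the carbonate-activated borate hands over its primary alkyl group, and reductive elimination forms C8'–C9' with retention of the 9'E geometry, faster than β-hydride elimination on the wide-bite-angle dppf complex; the closest known reaction type is the one-pot hydroboration/B-alkyl Suzuki–Miyaura coupling of alkenyl iodides, a closed-shell process that spares the radical-sensitive heptaene. Methanol and the carbonate already present then remove the C7 silyl cap (19 to 20), and copper(I), amine and 4 start a Sonogashira coupling (oxidative addition of the C6–OTf bond, copper acetylide transfer) that forms C6–C7. No ring is closed and no stereocentre is made: C3 and C3' come from 1, and the seven E alkenes are carried in by 17. The selectivities needed are vinyl over the tetrasubstituted C5'=C6' ring alkene (secured by the substitution pattern and the bulk of 9-BBN), B–H kept away from the polyene (9-BBN is kept below 6 in amount and water is added before 17), alkyl before alkynyl transfer (silyl cap, no copper in the second stage), and C–I before C–OTf (4 enters only after 17 is consumed and is used in excess because surplus borate can also take it).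

Step 10
Reactants: 21 bis-silyl ether
Product: 22 (3R,3'R)-7,8-didehydro-7',8'-dihydro-β,β-carotene-3,3'-diol (all-E; CNP0178054.1)
Conditions: TBAF, THF, rt
Reagents that add atoms: none
Why: Fluoride-induced cleavage of both secondary silyl ethers (Si–F bond formation) is non-acidic and non-oxidising, so the polyene geometry and the two carbinol centres should remain as set.

Compound list
1 | (4R,6R)-4-hydroxy-2,2,6-trimethylcyclohexanone | C[C@H]1C(=O)C(C)(C)C[C@H](O)C1 | starting material
2 | (4R,6R)-4-(tert-butyldimethylsilyloxy)-2,2,6-trimethylcyclohexanone | C[C@H]1C(=O)C(C)(C)C[C@H](O[Si](C)(C)C(C)(C)C)C1 | intermediate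
3 | lithium (4R)-4-(tert-butyldimethylsilyloxy)-2,6,6-trimethylcyclohex-1-en-1-olate | [Li+].CC1=C([O-])C(C)(C)C[C@H](O[Si](C)(C)C(C)(C)C)C1 | intermediate
4 | (4R)-4-(tert-butyldimethylsilyloxy)-2,6,6-trimethylcyclohex-1-en-1-yl trifluoromethanesulfonate | CC1=C(OS(=O)(=O)C(F)(F)F)C(C)(C)C[C@H](O[Si](C)(C)C(C)(C)C)C1 | intermediate
5 | tributyl(vinyl)stannane | C=C[Sn](CCCC)(CCCC)CCCC | starting material
6 | tert-butyl(dimethyl){[(1R)-4-ethenyl-3,5,5-trimethylcyclohex-3-en-1-yl]oxy}silane | CC1=C(C=C)C(C)(C)C[C@H](O[Si](C)(C)C(C)(C)C)C1 | intermediate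
7 | but-2-yn-1-ol | CC#CCO | starting material
8 | chloro(dicyclopentadienyl)[(2E)-4-(diisobutylaluminiooxy)but-2-en-2-yl]zirconium (Zr trans to CH2O; Cp drawn η1) | C/C(=C\CO[Al](CC(C)C)CC(C)C)[Zr](Cl)(C1C=CC=C1)C1C=CC=C1 | intermediate
9 | (2E)-3-iodobut-2-en-1-ol | C/C(I)=C\CO | intermediate
10 | diethyl [(2E)-3-iodobut-2-en-1-yl]phosphonate | C/C(I)=C\CP(=O)(OCC)OCC | intermediate
11 | (2E,4E,6E)-2,7-dimethylocta-2,4,6-trienedial | O=C/C(C)=C/C=C/C=C(C)/C=O | starting material
12 | sodium α-carbanion of 10 | [Na+].C/C(I)=C\[CH-]P(=O)(OCC)OCC | intermediate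
13 | (2E,4E,6E,8E,10E)-11-iodo-2,7-dimethyldodeca-2,4,6,8,10-pentaenal | O=C/C(C)=C/C=C/C=C(C)/C=C/C=C(\C)I | intermediate
14 | ethynyltrimethylsilane | C#C[Si](C)(C)C | starting material
15 | diethyl [(2E)-3-methyl-5-(trimethylsilyl)pent-2-en-4-yn-1-yl]phosphonate | C[Si](C)(C)C#C/C(C)=C/CP(=O)(OCC)OCC | intermediate
16 | sodium α-carbanion of 15 | [Na+].C[Si](C)(C)C#C/C(C)=C/[CH-]P(=O)(OCC)OCC | intermediate
17 | [(3E,5E,7E,9E,11E,13E,15E)-16-iodo-3,7,12-trimethylheptadeca-3,5,7,9,11,13,15-heptaen-1-yn-1-yl]trimethylsilane | C[Si](C)(C)C#C/C(C)=C/C=C/C(C)=C/C=C/C=C(C)/C=C/C=C(\C)I | intermediate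
18 | 9-{2-[(4R)-4-(tert-butyldimethylsilyloxy)-2,6,6-trimethylcyclohex-1-en-1-yl]ethyl}-9-borabicyclo[3.3.1]nonane | CC1=C(CCB2C3CCCC2CCC3)C(C)(C)C[C@H](O[Si](C)(C)C(C)(C)C)C1 | intermediate
19 | {(3E,5E,7E,9E,11E,13E,15E)-18-[(4R)-4-(tert-butyldimethylsilyloxy)-2,6,6-trimethylcyclohex-1-en-1-yl]-3,7,12,16-tetramethyloctadeca-3,5,7,9,11,13,15-heptaen-1-yn-1-yl}trimethylsilane | C[Si](C)(C)C#C/C(C)=C/C=C/C(C)=C/C=C/C=C(C)/C=C/C=C(\C)CCC1=C(C)C[C@@H](O[Si](C)(C)C(C)(C)C)CC1(C)C | intermediate
20 | C-desilylated 19 (terminal alkyne, all-E, 3'R) | C#C/C(C)=C/C=C/C(C)=C/C=C/C=C(C)/C=C/C=C(\C)CCC1=C(C)C[C@@H](O[Si](C)(C)C(C)(C)C)CC1(C)C | intermediate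
21 | (3R,3'R)-3,3'-bis(tert-butyldimethylsilyloxy)-7,8-didehydro-7',8'-dihydro-β,β-carotene (all-E) | CC1=C(C#C/C(C)=C/C=C/C(C)=C/C=C/C=C(C)/C=C/C=C(\C)CCC2=C(C)C[C@@H](O[Si](C)(C)C(C)(C)C)CC2(C)C)C(C)(C)C[C@H](O[Si](C)(C)C(C)(C)C)C1 | intermediate
22 | (3R,3'R)-7,8-didehydro-7',8'-dihydro-β,β-carotene-3,3'-diol (all-E) | CC1=C(C#C/C(C)=C/C=C/C(C)=C/C=C/C=C(C)/C=C/C=C(\C)CCC2=C(C)C[C@@H](O)CC2(C)C)C(C)(C)C[C@H](O)C1 | target

Total step count: 10
Longest linear sequence: 6 steps (steps 4, 5, 6, 8, 9, 10, from 7). The ring branch from 1 needs 5 steps (1, 2, 3, 9, 10).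

Steps most likely to fail

Step 9. In the third stage surplus alkylborate may compete with the copper acetylide for the slowly formed alkenylpalladium species of the hindered triflate. Long exposure of the full polyene to palladium, base and warmth may also scramble alkene geometry. The fallback sets out from 4 and 15 and comes back at 21. It gives up the three-component flask and closes the alkyne end first, at the C15 stage.
- Desilylative Sonogashira coupling of 15 with 4 (Pd(PPh3)4, CuI, K2CO3, MeOH/THF) should give diethyl [(2E)-5-{(4R)-4-(tert-butyldimethylsilyloxy)-2,6,6-trimethylcyclohex-1-en-1-yl}-3-methylpent-2-en-4-yn-1-yl]phosphonate F1.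
- Horner–Wadsworth–Emmons olefination of 13 with the sodium carbanion of F1 should give the ring-bearing all-E C29 heptaenynyl iodide F2.
- Borane 18, made separately from 6, is then joined to F2 in a plain two-component B-alkyl Suzuki–Miyaura coupling, which forms C8'–C9' as the last carbon–carbon bond and gives 21.

Step 6. Olefination may run on at the second formyl group, and the γ-iodo carbanion may decay while it waits for the poorly soluble dialdehyde. The fallback sets out from 11 and comes back at 13. It desymmetrises the dialdehyde before the olefination instead of relying on stoichiometry.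
- Trimethyl orthoformate with catalytic PPTS in MeOH masks one formyl group as (2E,4E,6E)-8,8-dimethoxy-2,7-dimethylocta-2,4,6-trienal F3. This is separated from recyclable 11 and diacetal.
- Carbanion 12 then meets a single, soluble aldehyde and should give (2E,4E,6E,8E,10E)-11-iodo-1,1-dimethoxy-2,7-dimethyldodeca-2,4,6,8,10-pentaene F4.
- Aqueous oxalic acid in THF releases 13.

Step 5. The zinc-promoted C–O activation may be sluggish because iodine disfavours positive charge build-up. If it ionises, allylic transposition or loss of alkene geometry may follow. The fallback sets out from 9 and comes back at 10. It replaces the ionising one-flask process by two SN2 displacements.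
- PBr3 in Et2O at 0 °C should give (2E)-1-bromo-3-iodobut-2-ene F5.
- Heating F5 in neat triethyl phosphite (classical Michaelis–Arbuzov reaction) should give 10.

Further compounds
F1 | step 9 | diethyl [(2E)-5-{(4R)-4-(tert-butyldimethylsilyloxy)-2,6,6-trimethylcyclohex-1-en-1-yl}-3-methylpent-2-en-4-yn-1-yl]phosphonate | CC1=C(C#C/C(C)=C/CP(=O)(OCC)OCC)C(C)(C)C[C@H](O[Si](C)(C)C(C)(C)C)C1
F2 | step 9 | all-E C29 heptaenynyl iodide (17 with the (4R)-4-(tert-butyldimethylsilyloxy)-2,6,6-trimethylcyclohex-1-en-1-yl ring in place of SiMe3) | CC1=C(C#C/C(C)=C/C=C/C(C)=C/C=C/C=C(C)/C=C/C=C(\C)I)C(C)(C)C[C@H](O[Si](C)(C)C(C)(C)C)C1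
F3 | step 6 | (2E,4E,6E)-8,8-dimethoxy-2,7-dimethylocta-2,4,6-trienal | COC(OC)/C(C)=C/C=C/C=C(C)/C=O
F4 | step 6 | (2E,4E,6E,8E,10E)-11-iodo-1,1-dimethoxy-2,7-dimethyldodeca-2,4,6,8,10-pentaene | COC(OC)/C(C)=C/C=C/C=C(C)/C=C/C=C(\C)I
F5 | step 5 | (2E)-1-bromo-3-iodobut-2-ene | C/C(I)=C\CBr
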